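**Assumption:** 6‑bromoisovanillin, 4‑bromo‑2,6‑dimethoxyphenol, (3‑ethoxy‑3‑oxopropyl)zinc bromide (0.5 M in THF) and tert‑butyl diethylphosphonoacetate are taken as commercial. The target is read as the (1R,2S,3S), all‑trans aryltetralin (5'‑methoxyisolariciresinol skeleton, 6‑OMe/7‑OH on the fused ring).

## Retrosynthetic overview

1. The usual C1–C(aryl) Friedel–Crafts closure of a dibenzylbutane or butyrolactone is avoided. The carbocycle is closed last at C2–C3 (the lignan 8–8' bond) by intramolecular oxidative coupling of a diester bis‑enolate.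
2. C2 and C3 are then set by thermodynamic epimerisation to the all‑equatorial diester, relayed from C1.
3. C1 is the only stereocentre set by a reagent: Rh/chiral‑diene asymmetric 1,4‑addition of a syringyl boronic acid to a ring‑A cinnamate.
4. The acyclic diester comes from 6‑bromoisovanillin: Negishi coupling installs the C4–C3 arm and HWE installs the C1=C2 arm.
5. Only one ring is formed (the cyclohexane of the tetralin); both arenes are bought.

## Route

**Step 1**
Reactants: 1, 2‑bromo‑5‑hydroxy‑4‑methoxybenzaldehyde (6‑bromoisovanillin); 2, benzyl bromide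
Product: 3, 5‑(benzyloxy)‑2‑bromo‑4‑methoxybenzaldehyde
Conditions: BnBr, K2CO3, DMF, rt
Reagents that add atoms: benzyl bromide, BrCc1ccccc1
Why: Williamson etherification of the only acidic OH; it masks the phenol for the later organometallic and LDA steps.

**Step 2**
Reactants: 3; 4, (3‑ethoxy‑3‑oxopropyl)zinc bromide
Product: 5, ethyl 3‑[4‑(benzyloxy)‑2‑formyl‑5‑methoxyphenyl]propanoate
Conditions: 4 (1.5 equiv), Pd(OAc)2 (2 mol%), SPhos (4 mol%), THF, rt→40 °C
Reagents that add atoms: (3‑ethoxy‑3‑oxopropyl)zinc bromide, CCOC(=O)CC[Zn]Br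
Why: Negishi sp2–sp3 coupling of an ortho‑formyl‑activated aryl bromide; alkylzinc halides do not add to the aldehyde without Lewis acid, so the CHO survives.

**Step 3**
Reactants: 5; 6, tert‑butyl diethylphosphonoacetate
Product: 7, tert‑butyl (2E)‑3‑[5‑(benzyloxy)‑2‑(3‑ethoxy‑3‑oxopropyl)‑4‑methoxyphenyl]prop‑2‑enoate
Conditions: 6, LiCl, DBU, MeCN, rt
Reagents that add atoms: tert‑butyl diethylphosphonoacetate, CCOP(=O)(OCC)CC(=O)OC(C)(C)C
Why: Horner–Wadsworth–Emmons olefination under Masamune–Roush conditions gives the E‑cinnamate and is too mild to enolise the ethyl ester.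

**Step 4**
Reactants: 8, 4‑bromo‑2,6‑dimethoxyphenol; 2, benzyl bromide
Product: 9, 2‑(benzyloxy)‑5‑bromo‑1,3‑dimethoxybenzene
Conditions: BnBr, K2CO3, DMF, 50 °C
Reagents that add atoms: benzyl bromide, BrCc1ccccc1
Why: Williamson etherification; the hindered phenol still alkylates cleanly with a benzylic halide.

**Step 5**
Reactants: 9; 10, triisopropyl borate
Product: 11, [4‑(benzyloxy)‑3,5‑dimethoxyphenyl]boronic acid
Conditions: n‑BuLi, THF, −78 °C; B(OiPr)3; then 1 M HCl, rt
Reagents that add atoms: triisopropyl borate, CC(C)OB(OC(C)C)OC(C)C; water, O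
Why: Br/Li exchange is much faster than any benzyl‑ether metalation at −78 °C; borate trapping and hydrolysis give the boronic acid.

**Step 6**
Reactants: 7; 11
Product: 12, tert‑butyl (3R)‑3‑[5‑(benzyloxy)‑2‑(3‑ethoxy‑3‑oxopropyl)‑4‑methoxyphenyl]‑3‑[4‑(benzyloxy)‑3,5‑dimethoxyphenyl]propanoate
Conditions: 11 (2 equiv), [RhCl(C2H4)2]2 (2.5 mol%), chiral 2,5‑diphenylbicyclo[2.2.2]octa‑2,5‑diene (Ph‑bod*, 5.5 mol%), KOH (0.3 equiv), dioxane/H2O 10:1, 50 °C
Reagents that add atoms: boronic acid 11, COc1cc(B(O)O)cc(OC)c1OCc1ccccc1 (aryl group transferred)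
Why: Hayashi–Miyaura Rh‑catalysed asymmetric 1,4‑arylation of a tert‑butyl cinnamate; the diene enantiomer is chosen so the aryl‑Rh adds to the Si face of Cβ, which gives the 3R diarylmethine (future C1). The sense is to be confirmed by chiral HPLC and rotation on the first batch.

**Step 7**
Reactants: 12
Product: 13, 2‑tert‑butyl 3‑ethyl (1R)‑7‑(benzyloxy)‑1‑[4‑(benzyloxy)‑3,5‑dimethoxyphenyl]‑6‑methoxy‑1,2,3,4‑tetrahydronaphthalene‑2,3‑dicarboxylate, as a mixture of C2/C3 diastereomers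
Conditions: LDA (2.3 equiv), THF, −78 °C (12 added to the base); then anhydrous CuCl2 (2.5 equiv) in DMF, −78 °C→rt
Reagents that add atoms: none
Why: Intramolecular oxidative coupling of a diester bis‑enolate (Cu(II) single‑electron oxidation, or α‑halogenation then 6‑exo SN2 by the second enolate; both give the same product) forms C2–C3 and closes the six‑membered ring. C1 is not acidic enough to be touched, and the C2/C3 ratio does not matter because of step 8.

**Step 8**
Reactants: 13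
Product: 14, 2‑tert‑butyl 3‑ethyl (1R,2S,3S)‑7‑(benzyloxy)‑1‑[4‑(benzyloxy)‑3,5‑dimethoxyphenyl]‑6‑methoxy‑1,2,3,4‑tetrahydronaphthalene‑2,3‑dicarboxylate
Conditions: t‑BuOK (0.5 equiv), THF/t‑BuOH, rt→40 °C
Reagents that add atoms: none
Why: Base‑mediated thermodynamic epimerisation of both ester α‑centres converges on the all‑equatorial 1,2‑trans‑2,3‑trans isomer, so the fixed C1 (R) dictates 2S,3S; any ester exchange is irrelevant because both esters are reduced next.

**Step 9**
Reactants: 14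
Product: 15, [(1R,2S,3S)‑7‑(benzyloxy)‑1‑[4‑(benzyloxy)‑3,5‑dimethoxyphenyl]‑6‑methoxy‑1,2,3,4‑tetrahydronaphthalene‑2,3‑diyl]dimethanol
Conditions: LiAlH4, THF, 0 °C→reflux
Reagents that add atoms: none
Why: Hydride reduction of both esters to primary alcohols; no stereocentre is epimerisable once the carbonyls are gone, and benzyl ethers are inert.

**Step 10**
Reactants: 15
Product: 16, 4‑[(1R,2S,3S)‑7‑hydroxy‑2,3‑bis(hydroxymethyl)‑6‑methoxy‑1,2,3,4‑tetrahydronaphthalen‑1‑yl]‑2,6‑dimethoxyphenol (target, CID70697973)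
Conditions: H2 (1 atm), 10% Pd/C, EtOAc/MeOH, rt
Reagents that add atoms: none
Why: Hydrogenolysis of both aryl benzyl ethers; the diarylmethine C–H, the primary alcohols and the electron‑rich rings are untouched under these conditions.

## Compound list

1 | 2‑bromo‑5‑hydroxy‑4‑methoxybenzaldehyde | O=Cc1cc(O)c(OC)cc1Br | starting material
2 | benzyl bromide | BrCc1ccccc1 | starting material
3 | 5‑(benzyloxy)‑2‑bromo‑4‑methoxybenzaldehyde | O=Cc1cc(OCc2ccccc2)c(OC)cc1Br | intermediate
4 | (3‑ethoxy‑3‑oxopropyl)zinc bromide | CCOC(=O)CC[Zn]Br | starting material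
5 | ethyl 3‑[4‑(benzyloxy)‑2‑formyl‑5‑methoxyphenyl]propanoate | CCOC(=O)CCc1cc(OC)c(OCc2ccccc2)cc1C=O | intermediate
6 | tert‑butyl diethylphosphonoacetate | CCOP(=O)(OCC)CC(=O)OC(C)(C)C | starting material
7 | tert‑butyl (2E)‑3‑[5‑(benzyloxy)‑2‑(3‑ethoxy‑3‑oxopropyl)‑4‑methoxyphenyl]prop‑2‑enoate | CCOC(=O)CCc1cc(OC)c(OCc2ccccc2)cc1/C=C/C(=O)OC(C)(C)C | intermediate
8 | 4‑bromo‑2,6‑dimethoxyphenol | COc1cc(Br)cc(OC)c1O | starting material
9 | 2‑(benzyloxy)‑5‑bromo‑1,3‑dimethoxybenzene | COc1cc(Br)cc(OC)c1OCc1ccccc1 | intermediate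
10 | triisopropyl borate | CC(C)OB(OC(C)C)OC(C)C | starting material
11 | [4‑(benzyloxy)‑3,5‑dimethoxyphenyl]boronic acid | COc1cc(B(O)O)cc(OC)c1OCc1ccccc1 | intermediate
12 | tert‑butyl (3R)‑3‑[5‑(benzyloxy)‑2‑(3‑ethoxy‑3‑oxopropyl)‑4‑methoxyphenyl]‑3‑[4‑(benzyloxy)‑3,5‑dimethoxyphenyl]propanoate | CCOC(=O)CCc1cc(OC)c(OCc2ccccc2)cc1[C@H](CC(=O)OC(C)(C)C)c1cc(OC)c(OCc2ccccc2)c(OC)c1 | intermediate
13 | 2‑tert‑butyl 3‑ethyl (1R)‑7‑(benzyloxy)‑1‑[4‑(benzyloxy)‑3,5‑dimethoxyphenyl]‑6‑methoxy‑1,2,3,4‑tetrahydronaphthalene‑2,3‑dicarboxylate (C2/C3 mixture) | COc1cc2c(cc1OCc1ccccc1)[C@@H](c1cc(OC)c(OCc3ccccc3)c(OC)c1)C(C(=O)OC(C)(C)C)C(C(=O)OCC)C2 | intermediate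
14 | 2‑tert‑butyl 3‑ethyl (1R,2S,3S)‑7‑(benzyloxy)‑1‑[4‑(benzyloxy)‑3,5‑dimethoxyphenyl]‑6‑methoxy‑1,2,3,4‑tetrahydronaphthalene‑2,3‑dicarboxylate | COc1cc2c(cc1OCc1ccccc1)[C@@H](c1cc(OC)c(OCc3ccccc3)c(OC)c1)[C@H](C(=O)OC(C)(C)C)[C@@H](C(=O)OCC)C2 | intermediate
15 | [(1R,2S,3S)‑7‑(benzyloxy)‑1‑[4‑(benzyloxy)‑3,5‑dimethoxyphenyl]‑6‑methoxy‑1,2,3,4‑tetrahydronaphthalene‑2,3‑diyl]dimethanol | COc1cc2c(cc1OCc1ccccc1)[C@@H](c1cc(OC)c(OCc3ccccc3)c(OC)c1)[C@H](CO)[C@@H](CO)C2 | intermediate
16 | 4‑[(1R,2S,3S)‑7‑hydroxy‑2,3‑bis(hydroxymethyl)‑6‑methoxy‑1,2,3,4‑tetrahydronaphthalen‑1‑yl]‑2,6‑dimethoxyphenol | COc1cc2c(cc1O)[C@@H](c1cc(OC)c(O)c(OC)c1)[C@H](CO)[C@@H](CO)C2 | target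

## Summary

**Total steps:** 10.
**Longest linear sequence:** 8 (steps 1, 2, 3, 6, 7, 8, 9, 10); steps 4–5 are a two‑step convergent branch.

**Three steps most likely to fail, with fallbacks**

1. **Step 7, oxidative bis‑enolate ring closure.** Risks are oligomerisation, seven‑membered Dieckmann condensation and simple α‑halogenation. Fallback: close the ring at C3–C4 by enolate benzylation instead.
   - Start from 6‑bromovanillin, turning CHO into CH2OTBS and Br into the tert‑butyl cinnamate by Heck reaction.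
   - Carry out the same Rh arylation, then alkylate the C2 ester enolate with ethyl bromoacetate.
   - Convert CH2OTBS to CH2Br and cyclise with LiHMDS (6‑exo‑tet); the product rejoins the route at 13.

2. **Step 6, Rh asymmetric arylation.** The ortho‑substituted, electron‑rich cinnamate may be slow or give lower ee. Fallback: auxiliary control. Convert the cinnamate to its N‑enoyl Evans oxazolidinone, add the aryl Grignard from 9 with CuBr·SMe2, then cleave the auxiliary to the ester.

3. **Step 8, epimerisation to all‑trans.** The equilibrium may be incomplete, or the hindered C2–H next to the tert‑butyl ester may exchange slowly. Fallback: move the equilibration to the dialdehyde level. Reduce the 13 mixture to the diols, oxidise to the dialdehydes (Swern), equilibrate with DBU (far more acidic α‑H, same all‑equatorial preference), then reduce with NaBH4 to 15.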